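The route rests on disconnecting the C3–C4 bond of the γ-butyrolactone. C4, the methine between the ring OCH2 (C5) and the benzylic CH2 of the dihydrobenzofuran unit, is read as the central methylene of a plain 3-arylpropyl chain, whose C–H bond sits 1,5 to a carbenoid carbon. A diastereoselective rhodium carbenoid C–H insertion of the chain's diazoacetate forges that bond, closes the five-membered lactone and sets C4 in one operation. Its precursor is the open-chain diazoacetate of a silyl-protected, enantiopure dihydrodehydrodiconiferyl alcohol. C3 is then set by trans-selective benzylation with a bromide carrying the erythro arylglycerol β-aryl ether, and one global desilylation ends the synthesis.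

Key step: step 14

Assumption (remark on the chemistry): Rh2(4R-MPPIM)4 is taken to be the catalyst enantiomer that turns 3-arylpropyl diazoacetates into (R)-β-arylmethyl-γ-butyrolactones; should the sense of induction be the opposite, the 4S catalyst is used under identical conditions.

Abbreviations: TIPS = triisopropylsilyl, TBS = tert-butyldimethylsilyl, MOM = methoxymethyl.

Step 1
Reactants: 1 vanillin (4-hydroxy-3-methoxybenzaldehyde)
Product: 2 3-methoxy-4-(TIPS-oxy)benzaldehyde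
Conditions: TIPSCl, imidazole, DMF, rt
Reagents that add atoms: triisopropylsilyl chloride, CC(C)[Si](Cl)(C(C)C)C(C)C
Why: O-silylation of the phenol gives a fluoride-labile aryl silyl ether that should survive the boron aldol, hydride, acid and enolate steps ahead.

Step 2
Reactants: 3 eugenol (4-allyl-2-methoxyphenol)
Product: 4 4-allyl-2-bromo-6-methoxyphenol
Conditions: NBS, iPr2NH (cat.), CH2Cl2, 0 °C, dark
Reagents that add atoms: N-bromosuccinimide, O=C1CCC(=O)N1Br
Why: Amine-catalysed electrophilic aromatic bromination should go ortho to the free hydroxyl (para is blocked) and be much faster than attack on the isolated terminal alkene.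

Step 3
Reactants: 4 4-allyl-2-bromo-6-methoxyphenol
Product: 5 5-allyl-1-bromo-3-methoxy-2-(methoxymethoxy)benzene
Conditions: MOMCl, iPr2NEt, CH2Cl2, 0 °C to rt
Reagents that add atoms: chloromethyl methyl ether, COCCl
Why: Williamson-type O-alkylation masks the phenol as a MOM acetal that tolerates the organozinc coupling, saponification and boron enolate chemistry and is removed by acid exactly when the phenol is needed for ring closure.

Step 4
Reactants: 5 5-allyl-1-bromo-3-methoxy-2-(methoxymethoxy)benzene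
Product: 6 ethyl 2-[5-allyl-3-methoxy-2-(methoxymethoxy)phenyl]acetate
Conditions: BrZnCH2CO2Et, Pd2(dba)3 (cat.), XPhos (cat.), THF, 60 °C
Reagents that add atoms: (2-ethoxy-2-oxoethyl)zinc bromide, CCOC(=O)C[Zn]Br
Why: Negishi-type coupling of the Reformatsky reagent (α-arylation of a zinc ester enolate after oxidative addition of zerovalent palladium) installs the acetic ester on the hindered, electron-rich aryl bromide under nearly neutral conditions that leave the MOM ether and the allyl group alone.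

Step 5
Reactants: 6 ethyl 2-[5-allyl-3-methoxy-2-(methoxymethoxy)phenyl]acetate
Product: 7 2-[5-allyl-3-methoxy-2-(methoxymethoxy)phenyl]acetic acid
Conditions: LiOH·H2O, THF–MeOH–H2O, rt; then 1 M HCl to pH 4 at 0 °C
Reagents that add atoms: lithium hydroxide, [Li+].[OH-]
Why: Saponification followed by careful acidification (kept above pH 3 to spare the MOM acetal) gives the arylacetic acid.

Step 6
Reactants: 7 2-[5-allyl-3-methoxy-2-(methoxymethoxy)phenyl]acetic acid; 8 (S)-4-benzyl-1,3-oxazolidin-2-one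
Product: 10 (4S)-4-benzyl-3-{[5-allyl-3-methoxy-2-(methoxymethoxy)phenyl]acetyl}-1,3-oxazolidin-2-one, via mixed pivalic anhydride 9 (not isolated)
Conditions: PivCl, Et3N, THF, −20 °C; then 8, LiCl, −20 °C to rt
Reagents that add atoms: none
Why: N-acylation of the oxazolidinone through the mixed anhydride under the mild lithium chloride/triethylamine protocol attaches the auxiliary without strong base.

Step 7
Reactants: 10 (4S)-4-benzyl-3-{[5-allyl-3-methoxy-2-(methoxymethoxy)phenyl]acetyl}-1,3-oxazolidin-2-one; 2 3-methoxy-4-(TIPS-oxy)benzaldehyde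
Product: 12 (4S)-3-{(2S,3S)-2-[5-allyl-3-methoxy-2-(methoxymethoxy)phenyl]-3-hydroxy-3-[3-methoxy-4-(TIPS-oxy)phenyl]propanoyl}-4-benzyl-1,3-oxazolidin-2-one, via Z dibutylboron enolate 11 (not isolated)
Conditions: Bu2BOTf, iPr2NEt, CH2Cl2, −78 to 0 °C; then 2, −78 to 0 °C; pH 7 buffer, MeOH, 30% H2O2, 0 °C
Reagents that add atoms: none
Why: Evans syn aldol, in which the Z boron enolate reacts through a Zimmerman–Traxler chair on the face opposite the auxiliary benzyl group, fixes the aryl-bearing α-carbon (later C3 of the dihydrobenzofuran); the carbinol centre is also set but is not needed later.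

Step 8
Reactants: 12 the syn aldol adduct
Product: 13 (1S,2R)-2-[5-allyl-3-methoxy-2-(methoxymethoxy)phenyl]-1-[3-methoxy-4-(TIPS-oxy)phenyl]propane-1,3-diol
Conditions: LiBH4, MeOH (2 equiv), THF, 0 °C
Reagents that add atoms: none
Why: Reductive cleavage of the N-acyl oxazolidinone gives the 1,3-diol and returns the auxiliary without touching either stereocentre (the α-carbon becomes R only through a change in CIP priorities).

Step 9
Reactants: 13 (1S,2R)-2-[5-allyl-3-methoxy-2-(methoxymethoxy)phenyl]-1-[3-methoxy-4-(TIPS-oxy)phenyl]propane-1,3-diol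
Product: 15 {(2S,3R)-5-allyl-7-methoxy-2-[3-methoxy-4-(TIPS-oxy)phenyl]-2,3-dihydro-1-benzofuran-3-yl}methanol, via free phenol diol 14 (not isolated)
Conditions: conc. HCl (cat.), MeOH, 40 °C
Reagents that add atoms: none
Why: Acid cleaves the MOM acetal and ionises the p-silyloxybenzylic alcohol to a stabilised cation that the freed phenol traps in an SN1 ring closure; attack anti to the C3 hydroxymethyl group should give the favoured 2,3-trans ring (2S,3R) whatever the carbinol configuration was (stereoconvergent).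

Step 10
Reactants: 15 {(2S,3R)-5-allyl-7-methoxy-2-[3-methoxy-4-(TIPS-oxy)phenyl]-2,3-dihydro-1-benzofuran-3-yl}methanol
Product: 16 (2S,3R)-5-allyl-3-[(TBS-oxy)methyl]-7-methoxy-2-[3-methoxy-4-(TIPS-oxy)phenyl]-2,3-dihydro-1-benzofuran
Conditions: TBSCl, imidazole, DMF, rt
Reagents that add atoms: tert-butyldimethylsilyl chloride, CC(C)(C)[Si](C)(C)Cl
Why: Standard silylation of the only free hydroxyl gives an ether that survives hydroboration, amine bases, the carbenoid step and the lithium enolate and leaves with the other silyl groups at the end.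

Step 11
Reactants: 16 (2S,3R)-5-allyl-3-[(TBS-oxy)methyl]-7-methoxy-2-[3-methoxy-4-(TIPS-oxy)phenyl]-2,3-dihydro-1-benzofuran
Product: 18 3-{(2S,3R)-3-[(TBS-oxy)methyl]-7-methoxy-2-[3-methoxy-4-(TIPS-oxy)phenyl]-2,3-dihydro-1-benzofuran-5-yl}propan-1-ol, via B-alkyl-9-BBN borane 17 (not isolated)
Conditions: 9-BBN, THF, 0 °C to rt; then 30% H2O2, aq. NaOAc, 0 °C to rt
Reagents that add atoms: hydrogen peroxide, OO
Why: Anti-Markovnikov hydroboration of the terminal alkene with the bulky borane and buffered oxidation unmasks the 3-hydroxypropyl chain, the allyl group having served as a protecting-group-free precursor of the primary alcohol.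

Step 12
Reactants: 18 3-{(2S,3R)-3-[(TBS-oxy)methyl]-7-methoxy-2-[3-methoxy-4-(TIPS-oxy)phenyl]-2,3-dihydro-1-benzofuran-5-yl}propan-1-ol
Product: 19 the bromoacetate of 18 (3-arylpropyl 2-bromoacetate)
Conditions: BrCH2COBr, NaHCO3, MeCN, 0 °C
Reagents that add atoms: bromoacetyl bromide, BrCC(=O)Br
Why: Acylation of the primary alcohol with the acid bromide under bicarbonate buffering gives the bromoacetate without disturbing the silyl ethers.

Step 13
Reactants: 19 the bromoacetate of 18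
Product: 20 the diazoacetate of 18 (3-arylpropyl 2-diazoacetate)
Conditions: TsNHNHTs, DBU, THF, 0 °C
Reagents that add atoms: N,N'-ditosylhydrazine (supplies both nitrogen atoms), Cc1ccc(cc1)S(=O)(=O)NNS(=O)(=O)c1ccc(C)cc1
Why: N-alkylation of the ditosylhydrazine by the bromoacetate and base-induced loss of two sulfinates delivers the diazoacetate under mild conditions (diazo synthesis from a bromoacetate).

Step 14
Reactants: 20 the diazoacetate of 18
Product: 21 (4R)-4-({(2S,3R)-3-[(TBS-oxy)methyl]-7-methoxy-2-[3-methoxy-4-(TIPS-oxy)phenyl]-2,3-dihydro-1-benzofuran-5-yl}methyl)oxolan-2-one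
Conditions: Rh2(4R-MPPIM)4 (dirhodium tetrakis[methyl (4R)-2-oxo-1-(3-phenylpropanoyl)imidazolidine-4-carboxylate], 2 mol %), CH2Cl2, reflux, 20 added over 10 h at high dilution
Reagents that add atoms: none
Why: The chiral dirhodium carboxamidate expels dinitrogen from the diazoacetate to give an electrophilic rhodium carbenoid, which inserts through a concerted three-centre transition state into a C–H bond of the central chain methylene and so forms the C3–C4 bond and the lactone in one step. The closest known reaction type is the enantioselective intramolecular C–H insertion of diazoacetates of primary alcohols catalysed by chiral dirhodium carboxamidates. The γ-lactone closes by 1,5-insertion, the normal ring size for carbenoid C–H insertion. The new stereocentre C4 arises from discrimination between the two diastereotopic hydrogens of a prochiral CH2 group and is controlled by the catalyst, whose ester and N-acyl arms on the four carboxamidate ligands allow only one orientation of the tethered chain, while the dihydrobenzofuran stereocentres are too remote to interfere. The step needs site selectivity for the β C–H over the benzylic γ C–H (six-membered lactone), the OCH2 C–H (four-membered lactone) and the arene, and the ester tether secures this because it places only that methylene 1,5 to the carbenoid carbon, with the silyl ethers and ring C–H bonds out of reach. Slow addition at high dilution should suppress carbene dimerisation.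

Step 15
Reactants: 22 methyl vanillate (methyl 4-hydroxy-3-methoxybenzoate); 23 (R)-4-benzyl-3-(chloroacetyl)-1,3-oxazolidin-2-one
Product: 24 methyl 4-{2-[(4R)-4-benzyl-2-oxo-1,3-oxazolidin-3-yl]-2-oxoethoxy}-3-methoxybenzoate
Conditions: K2CO3, NaI (cat.), acetone, rt to 45 °C
Reagents that add atoms: none
Why: SN2 displacement of the activated α-chloride (iodide catalysis) by the phenoxide gives the aryloxyacetyl imide in one step, the soft phenoxide attacking carbon and not the imide carbonyls.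

Step 16
Reactants: 24 methyl 4-{2-[(4R)-4-benzyl-2-oxo-1,3-oxazolidin-3-yl]-2-oxoethoxy}-3-methoxybenzoate; 2 3-methoxy-4-(TIPS-oxy)benzaldehyde
Product: 26 methyl 4-({(2R,3S)-1-[(4R)-4-benzyl-2-oxo-1,3-oxazolidin-3-yl]-3-hydroxy-3-[3-methoxy-4-(TIPS-oxy)phenyl]-1-oxopropan-2-yl}oxy)-3-methoxybenzoate (syn threo adduct), via Z dibutylboron enolate 25 (not isolated)
Conditions: Bu2BOTf, iPr2NEt, CH2Cl2, −78 to 0 °C; then 2, −78 to 0 °C; pH 7 buffer, MeOH, 30% H2O2, 0 °C
Reagents that add atoms: none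
Why: Evans syn aldol of the Z boron enolate through a Zimmerman–Traxler chair; with the R auxiliary the aldehyde adds to the face opposite the benzyl group, which sets the aryloxy-bearing carbon as the target requires (S at C8 of the final arylglycerol unit) and the carbinol carbon syn to it.

Step 17
Reactants: 26 the syn threo aldol adduct
Product: 27 methyl 4-({(2R,3R)-1-[(4R)-4-benzyl-2-oxo-1,3-oxazolidin-3-yl]-3-[3-methoxy-4-(TIPS-oxy)phenyl]-3-[(4-nitrobenzoyl)oxy]-1-oxopropan-2-yl}oxy)-3-methoxybenzoate (anti erythro ester)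
Conditions: 4-nitrobenzoic acid, PPh3, DIAD, toluene–THF, −20 °C to rt
Reagents that add atoms: 4-nitrobenzoic acid, OC(=O)c1ccc(cc1)[N+](=O)[O-]
Why: Mitsunobu esterification inverts the benzylic carbinol centre by SN2 displacement of the alkoxyphosphonium ion with 4-nitrobenzoate, turning the threo adduct into the erythro series; the electron-withdrawing imide and aryloxy groups next to the carbinol disfavour ionisation and so support clean inversion.

Step 18
Reactants: 27 the anti erythro 4-nitrobenzoate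
Product: 28 methyl 4-({(1R,2S)-1,3-dihydroxy-1-[3-methoxy-4-(TIPS-oxy)phenyl]propan-2-yl}oxy)-3-methoxybenzoate
Conditions: LiBH4, MeOH (4 equiv), THF, 0 °C
Reagents that add atoms: none
Why: Lithium borohydride cleaves the imide reductively to the primary alcohol and removes the activated 4-nitrobenzoate, while the electron-rich methyl benzoate should be reduced much more slowly, giving the erythro 1,3-diol.

Step 19
Reactants: 28 the erythro diol
Product: 29 methyl 4-({(1R,2S)-1,3-bis(TBS-oxy)-1-[3-methoxy-4-(TIPS-oxy)phenyl]propan-2-yl}oxy)-3-methoxybenzoate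
Conditions: TBSOTf, 2,6-lutidine, CH2Cl2, −78 to 0 °C
Reagents that add atoms: tert-butyldimethylsilyl triflate, CC(C)(C)[Si](C)(C)OS(=O)(=O)C(F)(F)F
Why: The silyl triflate with a hindered pyridine base silylates both the primary and the hindered secondary benzylic hydroxyl.

Step 20
Reactants: 29 the bis-TBS ester
Product: 30 [4-({(1R,2S)-1,3-bis(TBS-oxy)-1-[3-methoxy-4-(TIPS-oxy)phenyl]propan-2-yl}oxy)-3-methoxyphenyl]methanol
Conditions: iBu2AlH (DIBAL-H), CH2Cl2, −78 °C
Reagents that add atoms: none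
Why: Hydride reduction of the aryl ester gives the benzylic alcohol, silyl ethers being inert to this reagent at low temperature.

Step 21
Reactants: 30 the benzylic alcohol
Product: 31 4-(bromomethyl)-1-({(1R,2S)-1,3-bis(TBS-oxy)-1-[3-methoxy-4-(TIPS-oxy)phenyl]propan-2-yl}oxy)-2-methoxybenzene
Conditions: CBr4, PPh3, 2,6-lutidine (buffer), CH2Cl2, 0 °C; used at once
Reagents that add atoms: carbon tetrabromide, BrC(Br)(Br)Br
Why: Appel bromination converts the benzylic alcohol into the bromide under neutral conditions that spare the acid-labile benzylic silyl ether.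

Step 22
Reactants: 21 the (4R)-lactone; 31 the benzylic bromide
Product: 33 (3R,4R)-3-[4-({(1R,2S)-1,3-bis(TBS-oxy)-1-[3-methoxy-4-(TIPS-oxy)phenyl]propan-2-yl}oxy)-3-methoxybenzyl]-4-({(2S,3R)-3-[(TBS-oxy)methyl]-7-methoxy-2-[3-methoxy-4-(TIPS-oxy)phenyl]-2,3-dihydro-1-benzofuran-5-yl}methyl)oxolan-2-one, via lithium enolate 32 (not isolated)
Conditions: LiN(iPr)2 (LDA), THF, −78 °C; then 31, DMPU, −78 to −40 °C
Reagents that add atoms: none
Why: The lithium enolate of the β-substituted butyrolactone is alkylated on the face anti to the C4 substituent (1,2-induction in the five-membered enolate), which sets C3 as R and gives the trans-3,4-disubstituted lactone, also the thermodynamically preferred isomer.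

Step 23
Reactants: 33 the pentasilylated lactone
Product: 34 (3R,4R)-3-(4-{[(1R,2S)-1,3-dihydroxy-1-(4-hydroxy-3-methoxyphenyl)propan-2-yl]oxy}-3-methoxybenzyl)-4-{[(2S,3R)-2-(4-hydroxy-3-methoxyphenyl)-3-(hydroxymethyl)-7-methoxy-2,3-dihydro-1-benzofuran-5-yl]methyl}oxolan-2-one (CNP0298853.1)
Conditions: Bu4NF, AcOH (1:1), THF, 0 °C to rt
Reagents that add atoms: none
Why: Buffered fluoride removes the three TBS and two TIPS groups in one operation, acetic acid keeping the medium near neutral so that the lactone, the benzylic alcohol and the phenols are not exposed to strong base.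

Compound list
1 | vanillin | COc1cc(C=O)ccc1O | starting material
2 | 3-methoxy-4-(TIPS-oxy)benzaldehyde | COc1cc(C=O)ccc1O[Si](C(C)C)(C(C)C)C(C)C | intermediate
3 | eugenol | C=CCc1ccc(O)c(OC)c1 | starting material
4 | 4-allyl-2-bromo-6-methoxyphenol | C=CCc1cc(Br)c(O)c(OC)c1 | intermediate
5 | 5-allyl-1-bromo-3-methoxy-2-(methoxymethoxy)benzene | C=CCc1cc(Br)c(OCOC)c(OC)c1 | intermediate
6 | ethyl 2-[5-allyl-3-methoxy-2-(methoxymethoxy)phenyl]acetate | C=CCc1cc(CC(=O)OCC)c(OCOC)c(OC)c1 | intermediate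
7 | 2-[5-allyl-3-methoxy-2-(methoxymethoxy)phenyl]acetic acid | C=CCc1cc(CC(=O)O)c(OCOC)c(OC)c1 | intermediate
8 | (S)-4-benzyl-1,3-oxazolidin-2-one | O=C1N[C@@H](Cc2ccccc2)CO1 | starting material
9 | mixed pivalic anhydride of 7 (not isolated) | C=CCc1cc(CC(=O)OC(=O)C(C)(C)C)c(OCOC)c(OC)c1 | intermediate
10 | (4S)-4-benzyl-3-{[5-allyl-3-methoxy-2-(methoxymethoxy)phenyl]acetyl}-1,3-oxazolidin-2-one | C=CCc1cc(CC(=O)N2[C@@H](Cc3ccccc3)COC2=O)c(OCOC)c(OC)c1 | intermediate
11 | Z dibutylboron enolate of 10 (not isolated) | CCCCB(CCCC)O/C(=C\c1cc(CC=C)cc(OC)c1OCOC)N1[C@@H](Cc2ccccc2)COC1=O | intermediate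
12 | (2S,3S) syn aldol adduct on the (4S) auxiliary | O=C(N1[C@@H](Cc2ccccc2)COC1=O)[C@@H](c1cc(CC=C)cc(OC)c1OCOC)[C@H](O)c1ccc(O[Si](C(C)C)(C(C)C)C(C)C)c(OC)c1 | intermediate
13 | (1S,2R)-2-[5-allyl-3-methoxy-2-(methoxymethoxy)phenyl]-1-[3-methoxy-4-(TIPS-oxy)phenyl]propane-1,3-diol | OC[C@@H](c1cc(CC=C)cc(OC)c1OCOC)[C@H](O)c1ccc(O[Si](C(C)C)(C(C)C)C(C)C)c(OC)c1 | intermediate
14 | (1S,2R)-2-(5-allyl-2-hydroxy-3-methoxyphenyl)-1-[3-methoxy-4-(TIPS-oxy)phenyl]propane-1,3-diol (not isolated) | OC[C@@H](c1cc(CC=C)cc(OC)c1O)[C@H](O)c1ccc(O[Si](C(C)C)(C(C)C)C(C)C)c(OC)c1 | intermediate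
15 | {(2S,3R)-5-allyl-7-methoxy-2-[3-methoxy-4-(TIPS-oxy)phenyl]-2,3-dihydro-1-benzofuran-3-yl}methanol | C=CCc1cc(OC)c2c(c1)[C@H](CO)[C@@H](c1ccc(O[Si](C(C)C)(C(C)C)C(C)C)c(OC)c1)O2 | intermediate
16 | TBS ether of 15 | C=CCc1cc(OC)c2c(c1)[C@H](CO[Si](C)(C)C(C)(C)C)[C@@H](c1ccc(O[Si](C(C)C)(C(C)C)C(C)C)c(OC)c1)O2 | intermediate
17 | B-(3-arylpropyl)-9-borabicyclo[3.3.1]nonane from 16 (not isolated) | C1CC2CCCC(C1)B2CCCc1cc(OC)c2c(c1)[C@H](CO[Si](C)(C)C(C)(C)C)[C@@H](c1ccc(O[Si](C(C)C)(C(C)C)C(C)C)c(OC)c1)O2 | intermediate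
18 | 3-{(2S,3R)-3-[(TBS-oxy)methyl]-7-methoxy-2-[3-methoxy-4-(TIPS-oxy)phenyl]-2,3-dihydro-1-benzofuran-5-yl}propan-1-ol | OCCCc1cc(OC)c2c(c1)[C@H](CO[Si](C)(C)C(C)(C)C)[C@@H](c1ccc(O[Si](C(C)C)(C(C)C)C(C)C)c(OC)c1)O2 | intermediate
19 | bromoacetate of 18 | BrCC(=O)OCCCc1cc(OC)c2c(c1)[C@H](CO[Si](C)(C)C(C)(C)C)[C@@H](c1ccc(O[Si](C(C)C)(C(C)C)C(C)C)c(OC)c1)O2 | intermediate
20 | diazoacetate of 18 | [N-]=[N+]=CC(=O)OCCCc1cc(OC)c2c(c1)[C@H](CO[Si](C)(C)C(C)(C)C)[C@@H](c1ccc(O[Si](C(C)C)(C(C)C)C(C)C)c(OC)c1)O2 | intermediate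
21 | (4R)-4-({(2S,3R)-3-[(TBS-oxy)methyl]-7-methoxy-2-[3-methoxy-4-(TIPS-oxy)phenyl]-2,3-dihydro-1-benzofuran-5-yl}methyl)oxolan-2-one | O=C1C[C@@H](Cc2cc(OC)c3c(c2)[C@H](CO[Si](C)(C)C(C)(C)C)[C@@H](c2ccc(O[Si](C(C)C)(C(C)C)C(C)C)c(OC)c2)O3)CO1 | intermediate
22 | methyl vanillate | COC(=O)c1ccc(O)c(OC)c1 | starting material
23 | (R)-4-benzyl-3-(chloroacetyl)-1,3-oxazolidin-2-one | O=C(CCl)N1[C@H](Cc2ccccc2)COC1=O | starting material
24 | methyl 4-{2-[(4R)-4-benzyl-2-oxo-1,3-oxazolidin-3-yl]-2-oxoethoxy}-3-methoxybenzoate | COC(=O)c1ccc(OCC(=O)N2[C@H](Cc3ccccc3)COC2=O)c(OC)c1 | intermediate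
25 | Z dibutylboron enolate of 24 (not isolated) | CCCCB(CCCC)O/C(=C\Oc1ccc(C(=O)OC)cc1OC)N1[C@H](Cc2ccccc2)COC1=O | intermediate
26 | (2R,3S) syn (threo) aldol adduct on the (4R) auxiliary | COc1cc([C@H](O)[C@H](C(=O)N2[C@H](Cc3ccccc3)COC2=O)Oc2ccc(C(=O)OC)cc2OC)ccc1O[Si](C(C)C)(C(C)C)C(C)C | intermediate
27 | (2R,3R) anti (erythro) 4-nitrobenzoate on the (4R) auxiliary | COc1cc([C@@H](OC(=O)c2ccc(cc2)[N+](=O)[O-])[C@H](C(=O)N2[C@H](Cc3ccccc3)COC2=O)Oc2ccc(C(=O)OC)cc2OC)ccc1O[Si](C(C)C)(C(C)C)C(C)C | intermediate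
28 | methyl 4-({(1R,2S)-1,3-dihydroxy-1-[3-methoxy-4-(TIPS-oxy)phenyl]propan-2-yl}oxy)-3-methoxybenzoate | COc1cc([C@@H](O)[C@H](CO)Oc2ccc(C(=O)OC)cc2OC)ccc1O[Si](C(C)C)(C(C)C)C(C)C | intermediate
29 | methyl 4-({(1R,2S)-1,3-bis(TBS-oxy)-1-[3-methoxy-4-(TIPS-oxy)phenyl]propan-2-yl}oxy)-3-methoxybenzoate | COc1cc([C@@H](O[Si](C)(C)C(C)(C)C)[C@H](CO[Si](C)(C)C(C)(C)C)Oc2ccc(C(=O)OC)cc2OC)ccc1O[Si](C(C)C)(C(C)C)C(C)C | intermediate
30 | [4-({(1R,2S)-1,3-bis(TBS-oxy)-1-[3-methoxy-4-(TIPS-oxy)phenyl]propan-2-yl}oxy)-3-methoxyphenyl]methanol | COc1cc([C@@H](O[Si](C)(C)C(C)(C)C)[C@H](CO[Si](C)(C)C(C)(C)C)Oc2ccc(CO)cc2OC)ccc1O[Si](C(C)C)(C(C)C)C(C)C | intermediate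
31 | 4-(bromomethyl)-1-({(1R,2S)-1,3-bis(TBS-oxy)-1-[3-methoxy-4-(TIPS-oxy)phenyl]propan-2-yl}oxy)-2-methoxybenzene | COc1cc([C@@H](O[Si](C)(C)C(C)(C)C)[C@H](CO[Si](C)(C)C(C)(C)C)Oc2ccc(CBr)cc2OC)ccc1O[Si](C(C)C)(C(C)C)C(C)C | intermediate
32 | lithium enolate of 21 (not isolated) | [Li]OC1=C[C@@H](Cc2cc(OC)c3c(c2)[C@H](CO[Si](C)(C)C(C)(C)C)[C@@H](c2ccc(O[Si](C(C)C)(C(C)C)C(C)C)c(OC)c2)O3)CO1 | intermediate
33 | pentasilylated (3R,4R)-lactone | COc1cc([C@@H](O[Si](C)(C)C(C)(C)C)[C@H](CO[Si](C)(C)C(C)(C)C)Oc2ccc(C[C@H]3C(=O)OC[C@@H]3Cc3cc(OC)c4c(c3)[C@H](CO[Si](C)(C)C(C)(C)C)[C@@H](c3ccc(O[Si](C(C)C)(C(C)C)C(C)C)c(OC)c3)O4)cc2OC)ccc1O[Si](C(C)C)(C(C)C)C(C)C | intermediate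
34 | CNP0298853.1 | COc1cc([C@@H](O)[C@H](CO)Oc2ccc(C[C@H]3C(=O)OC[C@@H]3Cc3cc(OC)c4c(c3)[C@H](CO)[C@@H](c3ccc(O)c(OC)c3)O4)cc2OC)ccc1O | target

Total step count: 23.
Longest linear sequence: 15 steps (steps 2 to 14, then 22 and 23, from eugenol).

Steps most likely to fail

Step 14. The carbenoid may be diverted into insertion at the benzylic γ C–H, carbene dimerisation or reaction with traces of water, or the discrimination between the two methylene hydrogens may be poor on this large substrate. The fallback sets out from 18 and returns at 21, and makes the C3–C4 bond by auxiliary-controlled enolate alkylation instead. Alcohol 18 is oxidised (TEMPO, PhI(OAc)2, MeCN–H2O) to the 3-arylpropanoic acid F1. This is activated as its mixed pivalic anhydride F2 (PivCl, Et3N; not isolated) and coupled with 8 (LiCl) to the N-acyl oxazolidinone F3. Deprotonation with NaN(SiMe3)2 in THF at −78 °C gives the sodium Z enolate F4 (not isolated), which tert-butyl bromoacetate should alkylate on the face away from the benzyl group to give the (R)-configured succinate imide F5. LiBH4 reduces the imide selectively to the hydroxy tert-butyl ester F6, and catalytic KOtBu in THF at 0 °C lactonises it to 21.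

Step 17. Elimination across the β-hydroxy imide or partial ionisation of the electron-rich benzylic centre may compete with clean SN2 inversion. The fallback sets out from 26 and returns at 29, and replaces inversion by oxidation and chelation-controlled reduction. LiBH4 reduces 26 to the threo diol F7, and TBSCl with imidazole in CH2Cl2 at 0 °C silylates the primary hydroxyl selectively to give F8. Dess–Martin periodinane oxidises the benzylic alcohol to the α-aryloxy ketone F9. Reduction with Zn(BH4)2 in Et2O at −30 °C, where zinc ties the ketone oxygen to the 2-methoxyphenoxy group and hydride enters from the side of the α-hydrogen, should favour the erythro alcohol F10. TBSOTf with 2,6-lutidine then gives 29.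

Step 9. Before the phenol is unmasked, the benzylic cation may fragment with loss of formaldehyde, eliminate towards a stilbene, or the allyl double bond may migrate. The fallback sets out from 13 and returns at 15, and blocks the fragmentation by masking the primary hydroxyl. Both hydroxyls of 13 are acetylated (Ac2O, pyridine, DMAP) to the diacetate F11. TsOH in MeOH–CH2Cl2 at rt removes the MOM group to give the phenol diacetate F12 (not isolated), whose benzylic acetate ionises and closes to the trans-dihydrobenzofuran acetate F13. iBu2AlH at −78 °C then frees 15.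

Further compounds
F1 | step 14 | 3-{(2S,3R)-3-[(TBS-oxy)methyl]-7-methoxy-2-[3-methoxy-4-(TIPS-oxy)phenyl]-2,3-dihydro-1-benzofuran-5-yl}propanoic acid | OC(=O)CCc1cc(OC)c2c(c1)[C@H](CO[Si](C)(C)C(C)(C)C)[C@@H](c1ccc(O[Si](C(C)C)(C(C)C)C(C)C)c(OC)c1)O2
F2 | step 14 | mixed pivalic anhydride of F1 | CC(C)(C)C(=O)OC(=O)CCc1cc(OC)c2c(c1)[C@H](CO[Si](C)(C)C(C)(C)C)[C@@H](c1ccc(O[Si](C(C)C)(C(C)C)C(C)C)c(OC)c1)O2
F3 | step 14 | (4S)-4-benzyl-3-(3-arylpropanoyl)-1,3-oxazolidin-2-one from F1 | O=C(CCc1cc(OC)c2c(c1)[C@H](CO[Si](C)(C)C(C)(C)C)[C@@H](c1ccc(O[Si](C(C)C)(C(C)C)C(C)C)c(OC)c1)O2)N1[C@@H](Cc2ccccc2)COC1=O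
F4 | step 14 | sodium Z enolate of F3 | [Na]O/C(=C\Cc1cc(OC)c2c(c1)[C@H](CO[Si](C)(C)C(C)(C)C)[C@@H](c1ccc(O[Si](C(C)C)(C(C)C)C(C)C)c(OC)c1)O2)N1[C@@H](Cc2ccccc2)COC1=O
F5 | step 14 | tert-butyl (3R)-3-(arylmethyl)-4-[(4S)-4-benzyl-2-oxo-1,3-oxazolidin-3-yl]-4-oxobutanoate | O=C([C@@H](CC(=O)OC(C)(C)C)Cc1cc(OC)c2c(c1)[C@H](CO[Si](C)(C)C(C)(C)C)[C@@H](c1ccc(O[Si](C(C)C)(C(C)C)C(C)C)c(OC)c1)O2)N1[C@@H](Cc2ccccc2)COC1=O
F6 | step 14 | tert-butyl (3R)-3-(arylmethyl)-4-hydroxybutanoate | OC[C@@H](CC(=O)OC(C)(C)C)Cc1cc(OC)c2c(c1)[C@H](CO[Si](C)(C)C(C)(C)C)[C@@H](c1ccc(O[Si](C(C)C)(C(C)C)C(C)C)c(OC)c1)O2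
F7 | step 17 | methyl 4-({(1S,2S)-1,3-dihydroxy-1-[3-methoxy-4-(TIPS-oxy)phenyl]propan-2-yl}oxy)-3-methoxybenzoate (threo diol) | COc1cc([C@H](O)[C@H](CO)Oc2ccc(C(=O)OC)cc2OC)ccc1O[Si](C(C)C)(C(C)C)C(C)C
F8 | step 17 | primary TBS ether of F7 | COc1cc([C@H](O)[C@H](CO[Si](C)(C)C(C)(C)C)Oc2ccc(C(=O)OC)cc2OC)ccc1O[Si](C(C)C)(C(C)C)C(C)C
F9 | step 17 | methyl 4-({(2S)-3-(TBS-oxy)-1-[3-methoxy-4-(TIPS-oxy)phenyl]-1-oxopropan-2-yl}oxy)-3-methoxybenzoate | COc1cc(C(=O)[C@H](CO[Si](C)(C)C(C)(C)C)Oc2ccc(C(=O)OC)cc2OC)ccc1O[Si](C(C)C)(C(C)C)C(C)C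
F10 | step 17 | methyl 4-({(1R,2S)-3-(TBS-oxy)-1-hydroxy-1-[3-methoxy-4-(TIPS-oxy)phenyl]propan-2-yl}oxy)-3-methoxybenzoate (erythro alcohol) | COc1cc([C@@H](O)[C@H](CO[Si](C)(C)C(C)(C)C)Oc2ccc(C(=O)OC)cc2OC)ccc1O[Si](C(C)C)(C(C)C)C(C)C
F11 | step 9 | diacetate of 13 | CC(=O)OC[C@@H](c1cc(CC=C)cc(OC)c1OCOC)[C@H](OC(C)=O)c1ccc(O[Si](C(C)C)(C(C)C)C(C)C)c(OC)c1
F12 | step 9 | diacetate of 14 (free phenol) | CC(=O)OC[C@@H](c1cc(CC=C)cc(OC)c1O)[C@H](OC(C)=O)c1ccc(O[Si](C(C)C)(C(C)C)C(C)C)c(OC)c1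
F13 | step 9 | acetate of 15 | C=CCc1cc(OC)c2c(c1)[C@H](COC(C)=O)[C@@H](c1ccc(O[Si](C(C)C)(C(C)C)C(C)C)c(OC)c1)O2
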